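Each unit of starting material that reacts costs gas, so you reckon what is left over in this flask in gas.

starting material 2.7 M; gas phase 120 mM (held); time 25 min

    gas phase ⇌ dissolved gas, rate k1*(csat - [dissolved gas]) (k1 = 0.0136 /s, csat = 120 mM)
    starting material + dissolved gas ⇌ target (K2 = 12.7 /M, k2 = 0.0450 /M/s)
    dissolved gas + target → over-reacted product (k3 = 0.0422 /M/s)
    crystals ⇌ target, rate k4*(cs4 - [target]) while solid is left; crystals form when [target] > cs4 (cs4 = 0.22 M, k4 = 0.00752 /s)

- the target and crystals together standing at 25 min, as a percentage of the starting material charged
- concentration of dissolved gas in solution at 25 min, in percent of saturation

- Ask first what the end state must be. The over-reaction has no way back and the gas phase is held, so the end is over-reacted product, and that costs 2 units of gas per unit of starting material.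
- Now take the time scales, fastest first. With the charge as it stands, the forward reaction gives dissolved gas a half-life of 0.095 min, shorter than the 0.849 min half-life of transfer. So at the start I take transfer as the rate-limiting step and expect dissolved gas to stay low.
- That reaction leans towards target at the start, since its equilibrium constant times the starting material is 34, above 1.
- The last rung is supply. By 25 min transfer can bring at most 90.7 % of the charge: this is the gas budget, the most that transfer can deliver by the end of the run into a solution kept empty, per charge of starting material.
- The full bill would take at least 55.1 min, which is longer than the run. My reckoning stops here: target and crystals stay below the budget, and at least 9.30 % of the starting material remains.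
- The forecast gave 40 % and 27 %, on the ground that “gas transfer limits the reaction”; its yield is inside the budget.
- The simulation gives 38.9 % and 27.2 %, so the forecast held.
- This flask is not at rest at 25 min: 44.9 % of the starting material stands, with 16.1 % over-reacted. Counting target once and over-reacted product twice, 71.2 % of the charge in gas is spent, less than the budget. By 250 min the yield of this flask is 0 % and over-reacted product is 100 %.
- A second flask, like this one in all else, holds 0.68 M of starting material, and its budget is 360 % of its charge, above the bill of 2 charges. So supply no longer forbids the end state within the run. Computed, that second flask stands at 73.1 % over-reacted product, 10.6 % target and 16.2 % starting material.

The constants were set for the occasion.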